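The cycloheptenone is simplified by removing C2 (ring atoms: C1 ketone, C2 hydroxymethyl carbon, C3, C4, C5 quaternary, C6 enol-ester carbon, C7 acetonyl carbon). What remains is a cyclohexanone. A temporary cyclopentane joining the first chain carbon on C5 to the two-carbon arm on C6 makes it a rigid trans-hydrindanone, in which C5, C6 and C7 are set beforehand. One operation, dibromocarbene transfer to the C1=C3 silyl enol ether followed by cyclopropane opening, inserts C2, creates the C2=C3 enone and leaves bromine on C2 for hydroxymethylation. The precursor is the bis(trimethylsilyl) derivative, enol ether plus carbinol ether, of the ketal-protected acetonyl hydrindanone.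

Key step: step 11

Numbering: hydrindane numbering (C1–C7a) is used up to 13. From 15 on, the target ring numbering C1–C7 is used, with C1′ for the carbon on C5 and C1″, C2″ for the two carbons on C6 (the C1′–C2″ bond closes the cyclopentane). β is the face of the methyl group on C7a/C5 and α is the opposite face.
Assumption: the C1 carbinol centre in 26 and 28 is drawn as expected for hydride attack anti to the C7 side chain, and the lactol centre of 26 is left open; both are erased in steps 18 and 19, so their configuration does not matter.

Step 1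
Reactants: 1 ethyl levulinate
Product: 2 ethyl 3-(2-methyl-1,3-dioxolan-2-yl)propanoate
Conditions: HOCH2CH2OH, p-TsOH (cat.), toluene, reflux, Dean–Stark
Reagents that add atoms: ethylene glycol, OCCO
Why: Acid-catalysed ketalisation driven by azeotropic water removal masks the ketone that ends as the acetonyl carbonyl, while the ester is untouched.

Step 2
Reactants: 2 ketal ester
Product: 3 N-methoxy-N-methyl-3-(2-methyl-1,3-dioxolan-2-yl)propanamide
Conditions: MeNH(OMe)·HCl, iPrMgCl, THF, −20 to 0 °C
Reagents that add atoms: N,O-dimethylhydroxylamine hydrochloride, CNOC.Cl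
Why: Aminolysis of the ester by the chloromagnesium amide (Weinreb amide formation) runs under basic conditions that the dioxolane tolerates.

Step 3
Reactants: 3 Weinreb amide; 4 vinylmagnesium bromide
Product: 5 5-(2-methyl-1,3-dioxolan-2-yl)pent-1-en-3-one
Conditions: THF, −78 to 0 °C; inverse quench into cold aq. NH4Cl
Reagents that add atoms: vinylmagnesium bromide, C=C[Mg]Br
Why: Weinreb ketone synthesis: the chelated tetrahedral adduct survives until the quench, so only one vinyl group adds, and the cold inverse quench keeps the released amine from adding to the vinyl ketone.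

Step 4
Reactants: 5 ketal enone; 6 2-methylcyclopentane-1,3-dione
Product: 7 2-methyl-2-[5-(2-methyl-1,3-dioxolan-2-yl)-3-oxopentyl]cyclopentane-1,3-dione
Conditions: Et3N (cat.), MeCN, rt
Reagents that add atoms: none
Why: Amine-catalysed Michael addition of the acidic 1,3-dione to the unhindered vinyl ketone builds the (still prochiral) quaternary carbon without acid, so the ketal is safe.

Step 5
Reactants: 7 triketone
Product: 8 (7aS)-7a-methyl-4-[(2-methyl-1,3-dioxolan-2-yl)methyl]-2,3,7,7a-tetrahydro-1H-indene-1,5(6H)-dione
Conditions: (S)-phenylalanine, PPTS, DMSO, 50 °C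
Reagents that add atoms: none
Why: Hajos–Parrish–Eder–Sauer–Wiechert enamine aldol condensation: the primary amino acid forms the enamine of this internally substituted ketone more readily than proline and differentiates the two enantiotopic ring carbonyls in a hydrogen-bonded transition state, so the (S)-acid should give the 7aS centre (target C5), and the weak acid co-catalyst dehydrates without opening the dioxolane.

Step 6
Reactants: 8 enedione
Product: 9 (1S,7aS)-1-hydroxy enone (1β-OH, cis to the angular methyl)
Conditions: NaBH4, EtOH, −20 °C
Reagents that add atoms: none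
Why: Chemoselective borohydride reduction takes the saturated five-ring ketone rather than the tetrasubstituted enone, and hydride arrives on the α face away from the angular methyl to give the 1β carbinol.

Step 7
Reactants: 9 1β-carbinol
Product: 10 (1R,7aS)-1-(4-nitrobenzoyloxy) enone (1α-ester)
Conditions: 4-O2NC6H4CO2H, PPh3, DIAD, toluene, 0 to 60 °C
Reagents that add atoms: 4-nitrobenzoic acid, O=C(O)c1ccc(cc1)[N+](=O)[O-]
Why: Mitsunobu reaction: SN2 displacement of the oxyphosphonium ion by the acidic nitrobenzoate inverts C1 to α, as established for hindered 17β-hydroxy steroids, and the crystalline ester allows the enantiomeric purity to be raised by recrystallisation.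

Step 8
Reactants: 10 1α-nitrobenzoate
Product: 11 (1R,7aS)-1-hydroxy enone (1α-OH, trans to the angular methyl)
Conditions: K2CO3 (cat.), MeOH, rt
Reagents that add atoms: none
Why: Base-catalysed transesterification cleaves the activated benzoate at the acyl carbon, so the inverted carbinol is retained, and no epimerisable centre is present yet.

Step 9
Reactants: 11 1α-carbinol
Product: 12 (1R,3aS,4R,7aS)-1-hydroxy-7a-methyl-4-[(2-methyl-1,3-dioxolan-2-yl)methyl]octahydro-5H-inden-5-one (trans-fused; 3aα-H, 4α-H, side chain 4β)
Conditions: [Ir(cod)(PCy3)(py)]PF6 (cat.), H2 (pressure), CH2Cl2, rt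
Reagents that add atoms: none
Why: Hydroxyl-directed homogeneous hydrogenation: the homoallylic 1α-hydroxyl binds the cationic iridium centre and both hydrogens add syn to the α face of C3a=C4, which sets 3aS (target C6, trans fusion) and 4R (target C7, axial β side chain) as a kinetic outcome that equilibrating reductions could not give.

Step 10
Reactants: 12 hydroxy hydrindanone
Product: 13 (1R,3aS,4R,7aS)-7a-methyl-4-[(2-methyl-1,3-dioxolan-2-yl)methyl]-1,5-bis(trimethylsilyloxy)-2,3,3a,4,7,7a-hexahydro-1H-indene
Conditions: LiN(iPr)2, Me3SiCl (internal quench), THF, −78 to 0 °C; cold NaHCO3/pentane work-up, used crude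
Reagents that add atoms: chlorotrimethylsilane, C[Si](C)(C)Cl
Why: Kinetic enol silylation removes a proton from C6, the only α-methylene, and leaves the equatorial C4–H and the labile axial side chain untouched, while the alkoxide is silylated in the same flask; trimethylsilyl is chosen over a bulkier silyl ether because it must later leave a neopentyl-type carbinol next to an acid-sensitive ketal.

Step 11
Reactants: 13 bis(trimethylsilyl) precursor; 14 bromoform
Product: 17 trans-fused 2-bromo-1′α-hydroxy hydroazulenone, via dibromocyclopropane 15 (not isolated), via bromoenone silyl ether 16 (not isolated)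
Conditions: CHBr3, KOtBu, pentane, −30 to 20 °C; then citric acid (cat.), MeOH, 0 °C
Reagents that add atoms: bromoform, BrC(Br)Br
Why: tert-Butoxide deprotonates bromoform and α-elimination gives singlet dibromocarbene, which adds in a concerted [2+1] manner to the only electron-rich alkene of 13, from the α face opposite the angular methyl and the axial side chain, forming C2–C1 and C2–C3 in 15. On warming, the bromide lying endo to the six-membered ring ionises while the shared C1–C3 bond opens in a disrotatory cyclopropyl-to-allyl sense pushed by the silyloxy oxygen, and transfer of the silyl group to tert-butoxide leaves the 2-bromo enone 16. This is the known dihalocarbene ring enlargement of cyclic silyl enol ethers to 2-halo-2-enones. The three-membered ring is closed by cheletropic addition, whereas the seven-membered ring is not closed by cyclisation but results from scission of the zero-atom bridge of the bicyclo[4.1.0] unit. No lasting stereocentre is made (the two cyclopropane centres vanish), and C5, C6 and C7 are not touched, because C7 cannot enolise while C1 is masked and the base is consumed by bromoform and by the silyl bromide as the enone appears. Site selectivity comes from step 10, which placed the enol double bond toward the only α-methylene, and brief citric acid methanolysis then frees the C1′ carbinol without harming the ketal.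

Step 12
Reactants: 17 hydroxy bromoenone
Product: 18 trans-fused 2-bromo hydroazulene-1,1′-dione (bromoenone plus cyclopentanone)
Conditions: Dess–Martin periodinane, pyridine, CH2Cl2, 0 °C to rt
Reagents that add atoms: none
Why: Dess–Martin oxidation with pyridine buffering turns the secondary carbinol into the cyclopentanone under near-neutral conditions that spare the ketal, the bromoenone and C7.

Step 13
Reactants: 18 bromo diketone; 19 (tributylstannyl)methanol
Product: 20 2-(hydroxymethyl) diketone
Conditions: Pd(PPh3)4 (cat.), toluene, 90 °C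
Reagents that add atoms: (tributylstannyl)methanol, CCCC[Sn](CCCC)(CCCC)CO
Why: Stille coupling: oxidative addition of zerovalent palladium into the activated C2–Br bond, transfer of the hydroxymethyl group from tin and reductive elimination install the C2 substituent under neutral conditions with the alkene position retained.

Step 14
Reactants: 20 hydroxymethyl diketone
Product: 21 2-(tert-butyldimethylsilyloxymethyl) diketone
Conditions: TBSCl, imidazole, CH2Cl2, 0 °C to rt
Reagents that add atoms: tert-butyldimethylsilyl chloride, CC(C)(C)[Si](C)(C)Cl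
Why: Standard silylation of the primary allylic alcohol shields it from the two later oxidations and the acylation, and the group falls in the final acid step.

Step 15
Reactants: 21 silyl ether diketone
Product: 22 cyclopentanone-derived trimethylsilyl enol ether (C1′=C2″)
Conditions: LiN(iPr)2, Me3SiCl (internal quench), THF, −78 °C; used crude
Reagents that add atoms: chlorotrimethylsilane, C[Si](C)(C)Cl
Why: Kinetic enol silylation: the open C2″ methylene of the cyclopentanone (C5 is quaternary) is deprotonated faster than the crowded C7 methine or the γ-methylene C4 of the enone, and the internal quench traps the enolate before proton exchange can reach C7.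

Step 16
Reactants: 22 silyl enol ether
Product: 25 trans-fused δ-lactone (C1′ carbonyl and C2″–O), via seco aldehyde acid 23 (not isolated), via hydroxy acid 24 (not isolated)
Conditions: O3, CH2Cl2–MeOH, −78 °C; Me2S, −78 °C to rt; NaBH4, −78 °C; aq. citric acid work-up
Reagents that add atoms: ozone, [O-][O+]=O
Why: Ozonolysis attacks only the electron-rich enol ether (the enone alkene is deactivated) and cuts C1′–C2″ to acid and aldehyde, borohydride at −78 °C reduces the aldehyde alone, and the δ-hydroxy acid lactonises on acidification, which leaves the two termini at different oxidation levels and avoids a self-condensing 1,5-dialdehyde.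

Step 17
Reactants: 25 lactone
Product: 26 lactol with C1 allylic alcohol
Conditions: iBu2AlH, CH2Cl2, −78 °C; aq. potassium sodium tartrate
Reagents that add atoms: none
Why: Partial lactone reduction stops at the stable aluminium hemiacetal of the α-quaternary lactone while the enone is reduced 1,2 from the face anti to the C7 side chain, which removes the acidity of C7–H before the basic olefination.

Step 18
Reactants: 26 lactol; 27 methyltriphenylphosphonium bromide
Product: 28 5-vinyl diol (C1–OH and C2″–OH)
Conditions: Ph3PCH3Br, KOtBu (slightly less than the salt), THF, 0 to 40 °C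
Reagents that add atoms: methyltriphenylphosphonium bromide, C[P+](c1ccccc1)(c1ccccc1)c1ccccc1.[Br-]
Why: Wittig methylenation of the open hydroxy-aldehyde form of the lactol turns C1′ into a vinyl carbon and releases the C2″ alcohol, with no ketone, ester or epimerisable centre present to interfere.

Step 19
Reactants: 28 vinyl diol
Product: 29 5-vinyl enone aldehyde
Conditions: Dess–Martin periodinane, pyridine, CH2Cl2, 0 °C to rt
Reagents that add atoms: none
Why: One Dess–Martin oxidation restores the C1 enone and raises C2″ to the aldehyde under buffered conditions, erasing the transient C1 centre without disturbing C7.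

Step 20
Reactants: 29 enone aldehyde; 30 senecioic acid (3-methylbut-2-enoic acid)
Product: 31 (E)-enol senecioate
Conditions: 30, DCC, CH2Cl2 (anhydride preformed, urea filtered off); then 29, Et3N, DMAP, rt
Reagents that add atoms: senecioic acid, CC(C)=CC(=O)O
Why: Amine/DMAP enol esterification: only the aldehyde enolises under these mild conditions, O-acylation by the acylpyridinium ion should favour the E geometry because the very bulky C6 residue avoids the acyloxy group, and the anhydride limits ketene-type deconjugation of the acyl group.

Step 21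
Reactants: 31 vinyl enol ester; 32 carbon monoxide
Product: 33 3-(ring C5)propanal
Conditions: Rh(acac)(CO)2 (cat.), Xantphos, CO/H2 (20 bar), toluene, 70 °C
Reagents that add atoms: carbon monoxide, [C-]#[O+]
Why: Rhodium-catalysed hydroformylation: a vinyl group on a quaternary carbon cannot isomerise and for steric reasons takes the formyl group at its terminus, while the trisubstituted, conjugated and 1,2-disubstituted alkenes are too hindered to react.

Step 22
Reactants: 33 aldehyde; 34 isopropenylmagnesium bromide
Product: 35 (R)-isopropenyl carbinol (silyl ether and ketal still in place)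
Conditions: 34, ZnCl2, 1,4-dioxane (salts filtered off); (−)-MIB (cat.), toluene, 0 °C; aq. NH4Cl
Reagents that add atoms: isopropenylmagnesium bromide, C=C(C)[Mg]Br
Why: Catalytic asymmetric alkenylzinc addition: the amino-alkoxide zinc complex activates only the aldehyde (ketone and esters are inert to the diorganozinc), and the established facial preference of this ligand family corresponds here to the R carbinol, any minor epimer being a separable diastereomer.

Step 23
Reactants: 35 protected precursor
Product: 36 target CNP0257974.2
Conditions: 1 M aq. HCl, THF, 0 °C to rt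
Reagents that add atoms: water, O
Why: Mild specific-acid hydrolysis removes the ketone dioxolane and the primary allylic silyl ether far faster than it can hydrolyse the conjugated enol ester, ionise the allylic alcohol or enolise C7.

Compound list
1 | ethyl levulinate | CCOC(=O)CCC(C)=O | starting material
2 | ethyl 3-(2-methyl-1,3-dioxolan-2-yl)propanoate | CCOC(=O)CCC1(C)OCCO1 | intermediate
3 | N-methoxy-N-methyl-3-(2-methyl-1,3-dioxolan-2-yl)propanamide | CON(C)C(=O)CCC1(C)OCCO1 | intermediate
4 | vinylmagnesium bromide | C=C[Mg]Br | starting material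
5 | 5-(2-methyl-1,3-dioxolan-2-yl)pent-1-en-3-one | C=CC(=O)CCC1(C)OCCO1 | intermediate
6 | 2-methylcyclopentane-1,3-dione | CC1C(=O)CCC1=O | starting material
7 | 2-methyl-2-[5-(2-methyl-1,3-dioxolan-2-yl)-3-oxopentyl]cyclopentane-1,3-dione | CC1(CCC(=O)CCC2(C)OCCO2)C(=O)CCC1=O | intermediate
8 | (7aS)-enedione with 4-(ketal-methyl) group | C1CC(=O)[C@@]2(C)CCC(=O)C(CC3(C)OCCO3)=C21 | intermediate
9 | (1S,7aS)-1β-hydroxy enone | C1C[C@H](O)[C@@]2(C)CCC(=O)C(CC3(C)OCCO3)=C21 | intermediate
10 | (1R,7aS)-1α-(4-nitrobenzoyloxy) enone | C1C[C@@H](OC(=O)c3ccc(cc3)[N+](=O)[O-])[C@@]2(C)CCC(=O)C(CC4(C)OCCO4)=C21 | intermediate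
11 | (1R,7aS)-1α-hydroxy enone | C1C[C@@H](O)[C@@]2(C)CCC(=O)C(CC3(C)OCCO3)=C21 | intermediate
12 | (1R,3aS,4R,7aS)-1α-hydroxy trans-hydrindan-5-one, 4β side chain | C1C[C@@H](O)[C@@]2(C)CCC(=O)[C@H](CC3(C)OCCO3)[C@@H]21 | intermediate
13 | bis(trimethylsilyl) precursor (C5=C6 enol ether, 1α-silyl ether) | C1C[C@@H](O[Si](C)(C)C)[C@@]2(C)CC=C(O[Si](C)(C)C)[C@H](CC3(C)OCCO3)[C@@H]21 | intermediate
14 | bromoform | BrC(Br)Br | starting material
15 | α-face dibromocyclopropane adduct | C1C[C@@H](O[Si](C)(C)C)[C@@]2(C)C[C@H]4C(Br)(Br)[C@@]4(O[Si](C)(C)C)[C@H](CC3(C)OCCO3)[C@@H]21 | intermediate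
16 | trans-fused 2-bromo hydroazulenone, 1′α-trimethylsilyl ether | C1C[C@@H](O[Si](C)(C)C)[C@@]2(C)CC=C(Br)C(=O)[C@H](CC3(C)OCCO3)[C@@H]21 | intermediate
17 | trans-fused 2-bromo-1′α-hydroxy hydroazulenone (5β-Me, 6α-H, 7α-H) | C1C[C@@H](O)[C@@]2(C)CC=C(Br)C(=O)[C@H](CC3(C)OCCO3)[C@@H]21 | intermediate
18 | 2-bromo enone cyclopentanone | C1CC(=O)[C@@]2(C)CC=C(Br)C(=O)[C@H](CC3(C)OCCO3)[C@@H]21 | intermediate
19 | (tributylstannyl)methanol | CCCC[Sn](CCCC)(CCCC)CO | starting material
20 | 2-(hydroxymethyl) enone cyclopentanone | C1CC(=O)[C@@]2(C)CC=C(CO)C(=O)[C@H](CC3(C)OCCO3)[C@@H]21 | intermediate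
21 | 2-(TBS-oxymethyl) enone cyclopentanone | C1CC(=O)[C@@]2(C)CC=C(CO[Si](C)(C)C(C)(C)C)C(=O)[C@H](CC3(C)OCCO3)[C@@H]21 | intermediate
22 | C1′=C2″ trimethylsilyl enol ether | C1C=C(O[Si](C)(C)C)[C@@]2(C)CC=C(CO[Si](C)(C)C(C)(C)C)C(=O)[C@H](CC3(C)OCCO3)[C@@H]21 | intermediate
23 | seco aldehyde acid (C5–CO2H, C6–CH2CHO) | OC(=O)[C@@]1(C)CC=C(CO[Si](C)(C)C(C)(C)C)C(=O)[C@H](CC2(C)OCCO2)[C@@H]1CC=O | intermediate
24 | seco hydroxy acid | OC(=O)[C@@]1(C)CC=C(CO[Si](C)(C)C(C)(C)C)C(=O)[C@H](CC2(C)OCCO2)[C@@H]1CCO | intermediate
25 | trans-fused δ-lactone enone | C1COC(=O)[C@@]2(C)CC=C(CO[Si](C)(C)C(C)(C)C)C(=O)[C@H](CC3(C)OCCO3)[C@@H]21 | intermediate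
26 | lactol (anomers), C1β allylic alcohol | C1COC(O)[C@@]2(C)CC=C(CO[Si](C)(C)C(C)(C)C)[C@H](O)[C@H](CC3(C)OCCO3)[C@@H]21 | intermediate
27 | methyltriphenylphosphonium bromide | C[P+](c1ccccc1)(c1ccccc1)c1ccccc1.[Br-] | starting material
28 | 5-vinyl diol | C=C[C@@]1(C)CC=C(CO[Si](C)(C)C(C)(C)C)[C@H](O)[C@H](CC2(C)OCCO2)[C@@H]1CCO | intermediate
29 | 5-vinyl enone aldehyde | C=C[C@@]1(C)CC=C(CO[Si](C)(C)C(C)(C)C)C(=O)[C@H](CC2(C)OCCO2)[C@@H]1CC=O | intermediate
30 | senecioic acid | CC(C)=CC(=O)O | starting material
31 | 5-vinyl (E)-enol senecioate | C=C[C@@]1(C)CC=C(CO[Si](C)(C)C(C)(C)C)C(=O)[C@H](CC2(C)OCCO2)[C@@H]1/C=C/OC(=O)C=C(C)C | intermediate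
32 | carbon monoxide | [C-]#[O+] | starting material
33 | chain aldehyde (C5–CH2CH2CHO) | O=CCC[C@@]1(C)CC=C(CO[Si](C)(C)C(C)(C)C)C(=O)[C@H](CC2(C)OCCO2)[C@@H]1/C=C/OC(=O)C=C(C)C | intermediate
34 | isopropenylmagnesium bromide | C=C(C)[Mg]Br | starting material
35 | (R)-carbinol, TBS ether and ketal retained | C=C(C)[C@H](O)CC[C@@]1(C)CC=C(CO[Si](C)(C)C(C)(C)C)C(=O)[C@H](CC2(C)OCCO2)[C@@H]1/C=C/OC(=O)C=C(C)C | intermediate
36 | CNP0257974.2 | C=C(C)[C@H](O)CC[C@@]1(C)CC=C(CO)C(=O)[C@H](CC(C)=O)[C@@H]1/C=C/OC(=O)C=C(C)C | target

Total step count: 23. Longest linear sequence: 23 steps (1 to 36); all other components are purchased.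

Steps most likely to fail

1. Step 11. Possible failures:
- premature desilylation of the enol ether by tert-butoxide;
- slow carbene transfer to the hindered alkene;
- base-induced epimerisation at C7 once the enone has formed.

Fallback (sets out from 13, returns at 20): the same carbon is inserted as a methylene group without alkoxide base. Cyclopropanation with Et2Zn/CH2I2 gives the siloxycyclopropane F1. FeCl3 in DMF opens the shared bond oxidatively to the ring-enlarged 3-chloro ketone F2. NaOAc in warm MeOH eliminates hydrogen chloride and frees the carbinol to give the hydroxy cycloheptenone F3. I2/pyridine α-iodination gives the 2-iodo enone F4. Oxidation as in step 12 gives the iodo diketone F5, which enters the coupling of step 13 to give 20.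

2. Step 9. Possible failures:
- little or no hydrogen uptake at the tetrasubstituted, carbonyl-deactivated alkene;
- catalyst deactivation;
- competition of the ketal oxygens for the metal, with loss of facial control;
- acid-induced epimerisation at C4.

Fallback (sets out from 9, returns at 18): the face is controlled by shielding instead of coordination.
- The 1β-carbinol is kept and silylated (Et3SiCl, imidazole) to the triethylsilyl ether F6, in which the angular methyl and the silyloxy group both cover the β face.
- Neutral heterogeneous hydrogenation (H2, Pd/C, EtOAc) should then add hydrogen syn from the α face to give the hydrindanone F7.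
- Enol silylation as in step 10 gives the enol ether F8.
- The carbene conditions of step 11, without the methanolysis, lead through the dibromocyclopropane F9 to the bromoenone F10.
- HF·pyridine frees the 1′β-carbinol F11, and the oxidation of step 12 erases that centre to give 18.

Steps 7 and 8 are then not needed.

3. Step 20. Possible failures:
- poor control of the enol double-bond geometry;
- migration of the acyl double bond out of conjugation through ketene formation;
- amine-induced epimerisation at C7.

Fallback (sets out from 29, returns at 31): geometry and acyl transfer are separated. Et3SiOTf/Et3N at −78 °C converts the aldehyde into its triethylsilyl enol ether, and the geometry is secured by chromatography on deactivated silica to give the (E)-silyl enol ether F12. Senecioyl fluoride with catalytic Bu4NF in THF then transfers the acyl group to oxygen with retention of geometry and without amine base, giving 31.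

Further compounds
F1 | step 11 | α-face siloxycyclopropane | C1C[C@@H](O[Si](C)(C)C)[C@@]2(C)C[C@H]4C[C@@]4(O[Si](C)(C)C)[C@H](CC3(C)OCCO3)[C@@H]21
F2 | step 11 | ring-enlarged 3-chloro ketone (C3 epimers) | C1C[C@@H](O[Si](C)(C)C)[C@@]2(C)CC(Cl)CC(=O)[C@H](CC3(C)OCCO3)[C@@H]21
F3 | step 11 | 1′α-hydroxy cycloheptenone | C1C[C@@H](O)[C@@]2(C)CC=CC(=O)[C@H](CC3(C)OCCO3)[C@@H]21
F4 | step 11 | 2-iodo-1′α-hydroxy enone | C1C[C@@H](O)[C@@]2(C)CC=C(I)C(=O)[C@H](CC3(C)OCCO3)[C@@H]21
F5 | step 11 | 2-iodo enone cyclopentanone | C1CC(=O)[C@@]2(C)CC=C(I)C(=O)[C@H](CC3(C)OCCO3)[C@@H]21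
F6 | step 9 | 1β-triethylsilyloxy enone | C1C[C@H](O[Si](CC)(CC)CC)[C@@]2(C)CCC(=O)C(CC3(C)OCCO3)=C21
F7 | step 9 | 1β-triethylsilyloxy trans-hydrindanone | C1C[C@H](O[Si](CC)(CC)CC)[C@@]2(C)CCC(=O)[C@H](CC3(C)OCCO3)[C@@H]21
F8 | step 9 | its C5=C6 trimethylsilyl enol ether | C1C[C@H](O[Si](CC)(CC)CC)[C@@]2(C)CC=C(O[Si](C)(C)C)[C@H](CC3(C)OCCO3)[C@@H]21
F9 | step 9 | dibromocyclopropane adduct | C1C[C@H](O[Si](CC)(CC)CC)[C@@]2(C)C[C@H]4C(Br)(Br)[C@@]4(O[Si](C)(C)C)[C@H](CC3(C)OCCO3)[C@@H]21
F10 | step 9 | 2-bromo enone, 1′β-triethylsilyl ether | C1C[C@H](O[Si](CC)(CC)CC)[C@@]2(C)CC=C(Br)C(=O)[C@H](CC3(C)OCCO3)[C@@H]21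
F11 | step 9 | 2-bromo-1′β-hydroxy enone | C1C[C@H](O)[C@@]2(C)CC=C(Br)C(=O)[C@H](CC3(C)OCCO3)[C@@H]21
F12 | step 20 | (E)-triethylsilyl enol ether of 29 | C=C[C@@]1(C)CC=C(CO[Si](C)(C)C(C)(C)C)C(=O)[C@H](CC2(C)OCCO2)[C@@H]1/C=C/O[Si](CC)(CC)CC
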